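You read these flasks at 15 h, so for each one the useful question is how that time compares with the time ring closure needs at its temperature.

| flask | Zo | temperature | remark | time |
|---|---|---|---|---|
| gamma | 0.18 M | −10 °C | run made earlier |  |
| zeta | 0.72 M | 18 °C | run made earlier |  |
| green | 0.36 M | 25 °C |  | 15 h |
| teal | 0.36 M | −5 °C |  | 15 h |
| grey | 0.36 M | 10 °C |  | 15 h |
| amber | 0.36 M | 40 °C |  | 15 h |

| gamma: time / h | gamma: Ky / % | zeta: time / h | zeta: Ky / % |
|---|---|---|---|
| 8.00 | 0 | 1.33 | 10 |
| 25.0 | 6 | 2.50 | 9 |
| 30.0 | 0 | 4.00 | 17 |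
| 60.0 | 4 | 6.00 | 17 |
| 96.0 | 0 | 10.0 | 20 |
| 120 | 4 | 20.0 | 24 |

(each reading ± 2 percentage points)

- which flask leads in amount of Ky, in percent of the Zo charged ("all alike" within 1.5 percentage points) (green / teal / grey / amber / all alike)
- how much Ky is there at the end, in percent of the Zo charged: green
- how much Ky is there at the end, in percent of the Zo charged: teal
- how much Ky is there at the end, in percent of the Zo charged: grey
- how much Ky is there at the end, in percent of the Zo charged: amber

- what was read earlier has a scatter of 2 percentage points, one standard deviation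

Call the ring time τ the reading time divided by the fraction of the charge found as Ky, taken while that fraction is still small; this is then roughly the time constant of a first-order step, and I assume that Zo closes one molecule at a time, so that τ does not depend on the charge. In zeta, 17% after 4.00 h gives τ = 23.5 h at 18 °C. In gamma, 4% after 120 h gives 3000 h at −10 °C. Those two times give an activation energy E of 110 kJ mol⁻¹, and with it teal has τ = 1170 h.

The weak link is the gamma reading: its scatter is 2 percentage points, and the reading before it was 0%. So you reforge it by drawing one line through the origin and the gamma readings together, which gives τ = 3310 h and E = 113 kJ mol⁻¹. Teal then has τ = 1270 h, grey 87.5 h, green 7.90 h and amber 0.898 h. I commit to 1.18% Ky in teal, and to amber as leader, its ring time being shorter than those of green, grey and teal. For green and amber, τ is below 15 h, so my reckoning gives their order but no percentage.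

The forecast chose amber, with green 42% (25% to 58%), teal 2.5% (0.5% to 7%), grey 17% (9% to 27%) and amber 62% (32% to 82%). Its teal figure stands above mine. Its ground: “That means warmth favours the ring.”

The flasks gave green 38.3%, teal 1.65%, grey 14.1% and amber 60.6%, so amber led.

    2 Zo ⇌ Uv (K = 25.0 M⁻¹, k = 2.50 × 10⁻⁵ M⁻¹ s⁻¹, Ea = 68.0 kJ mol⁻¹, ΔH = −26.0 kJ mol⁻¹)
    Ky ⇌ Yx (K = 1.50, k = 2.20 × 10⁻⁵ s⁻¹, Ea = 92.0 kJ mol⁻¹, ΔH = −59.0 kJ mol⁻¹)
    Zo → Ky (k = 2.90 × 10⁻⁵ s⁻¹, Ea = 100 kJ mol⁻¹)
    (constants at 25 °C)

In amber, with a reckoned τ of 0.898 h, the passing of Zo into Ky had done half of its turnover up to 15.0 h by 0.916 h, the passing of 2 Zo into Uv had done so by 0.266 h, and Zo stood at 0.705% at 7.50 h. From then to 15.0 h, amber's Ky went from 59.3% to 60.6% and its Yx from 28.2% to 29.0%. The neighbour flask, amber's charge at 15 °C, has a reckoned τ of 38.2 h, longer than 15 h, and it ended with Zo at 52.0% and Ky at 23.5%.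

The numbers in the tables come from a simulation with made-up constants; the scatter is artificial.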